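## Structural features

The target is a 2,3-dihydrobenzofuran. Benzo ring A is fused through C3a–C7a to the five-membered oxygen ring B (O1, C2, C3), and a separate aryl ring C (3-hydroxy-4,5-dimethoxyphenyl) is attached to C2. Ring A carries a methoxy group at C7, next to the oxygen-bearing carbon C7a, and an (E)-prop-1-enyl group at C5, para to O1; C3 carries a methyl group. C2 and C3 are adjacent stereocentres, both S, with aryl and methyl trans on ring B. The fragile points are the C2–O1 bond (a benzylic ether carbon activated by the para-methoxy group of ring C, so acid can ionise it and scramble C2), the electron-rich propenyl styrene (sensitive to acid, oxidants, hydrogenation and palladium hydrides, also in its geometry) and the free phenol of ring C. The real difficulty is absolute control of the vicinal C2/C3 pair, because ring closures that form O1–C2 through a benzylic cation fix only the relative configuration. The plan exploits the fact that O1–C7a is an aryl–oxygen bond that touches neither stereocentre. C7a, flanked by the C7 methoxy carbon and C3a, is the phenol carbon of a vanillin-type arene, so it can carry a sulfonate leaving group while O1 arrives as the carbinol oxygen on C2.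

## Logic of the disconnections

**14 from 13.** The cut is the O–CH2 bond of the acetal on the ring C oxygen. The phenol must be masked because two palladium-catalysed steps run under base, where a free phenoxide would itself be arylated; an acetal is inert to every base and nucleophile used. Nothing is gained in skeleton, but the only acidic site is removed from all earlier intermediates. The demand is that the acetal must leave under acid too weak to ionise C2–O1 or protonate the propenyl group.

**13 from 12.** The cut is the aryl–oxygen bond O1–C7a. It is the one bond of ring B attached to neither stereocentre, so opening it turns the trans ring into an acyclic syn 1,2-pair (carbinol at the future C2, methyl-bearing carbon at the future C3) and keeps the closure away from the C2 cation. The gain is the loss of ring B. The demand is a C–O reductive elimination from a secondary benzylic alkoxide that must beat β-hydride elimination, on a sulfonate that must survive the base until the metal has inserted.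

**12 from 11.** The carbinol is returned to the ketone (the C1–H and O–H bonds are removed). The α-carbon of 11 lies between a carbonyl group and an aryl ring and is configurationally labile, so one enantioselective hydride delivery can set both centres while the ketone racemises. The gain is that both stereocentres disappear and racemic 11 suffices. The demand is that enolisation outruns reduction of the mismatched enantiomer, under a base that does not cleave the sulfonate, and that the matched enantiomer leads to the syn (1S,2S) pair.

**11 from 6 and 10.** The cut is the bond between the α-carbon and ring A (the future C3–C3a). It splits the molecule into two arenes of similar size, each three steps from a commercial benzaldehyde, which makes the route convergent. The demand is that the catalyst inserts into the C–I bond of 6 and leaves the neighbouring C–O sulfonate alone, that the base is too weak to attack sulfur, and that the enolate of 11 does not close onto the sulfonate-bearing carbon.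

**6 from 5, 2, 1 and 3.** The cuts are the propenyl C=C bond (back to the formyl group of 2 and the ylide 4 made from 3) and the O–S bond of the sulfonate (back to the phenol of 1). In 1 the four substituents already stand where ring A needs them: iodine where C3a forms its C–C bond, the phenol oxygen on the future C7a, methoxy on C7 and the formyl carbon where the propenyl group grows. Sulfonylation comes first, so that no oxidation-prone propenylphenol is ever handled and the aldehyde is at its most electrophilic. The demand is geometric: the ylide olefination is not E-selective, so 5 must be equilibrated to 6.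

**10 from 9, 8 and 7.** The cuts are the bond between the carbinol carbon and the ethyl group (ethyl addition to the aldehyde, then oxidation) and the acetal O–CH2 bond. 7 already has the full oxygenation pattern of ring C, so no arene functionalisation is needed. The only demand is that the acetal is in place before the organometallic reagent is used.

## Other disconnections considered

**Alternative 1:** The cut removes C2–C3 and O1–C2 together, so ring B is built from a ring A ortho-quinone methide and a one-carbon ring C unit.
- **Forward step:** Base would expel sulfinate from the phenol sulfone A2 to release the ethylidene quinone methide A3. The ylide from the chiral benzylic sulfonium salt A4 would add to the exocyclic carbon of A3 (C2–C3), and the phenoxide would displace the sulfide at the benzylic carbon (O1–C2) to give the bromide A1. A1 would still need a Suzuki–Miyaura propenylation and desilylation.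
- **In favour:** Two bonds, ring B and both stereocentres would come from one step, which is better bond economy than the chosen closure (one bond, no stereocentre). Anti-periplanar displacement in the betaine should favour the trans ring. The propenyl group would come last from a geometrically defined coupling partner, a better answer to the E geometry than olefination plus isomerisation.
- **Against:** Chirality must be relayed from a stoichiometric sulfonium reagent to two carbons, and for a semi-stabilised benzylic ylide adding to an alkyl-substituted quinone methide the level of enantiocontrol is hard to foresee. A 1,5-hydrogen shift from the methyl group could destroy A3 before the ylide adds. O1–C2 is formed at the very carbon whose ionisation erodes trans selectivity.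
- **Comparison:** The step count should be about equal. The absolute configuration would rest on a less predictable transfer than a ketone reduction with a well-understood catalyst model.

**Alternative 2:** The cut is O1–C2, with the C3 methyl group traced back to the CH2 of a cyclopropane.
- **Forward step:** Catalytic TfOH in hexafluoroisopropanol would protonate the CH2 carbon of the trans-diarylcyclopropane A6 and cleave its bond to the ring C benzylic carbon. The ortho phenol would capture the cation, forming O1–C2 and closing ring B to the ester A5.
- **In favour:** C3 is stored in a cyclopropane carbon that cannot epimerise, which is better than a racemisable α-aryl ketone (although the chosen plan turns that lability to use). The key step needs only a catalytic acid and no transition metal, which is better in cost and simplicity. The ester at C5 tolerates the acid.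
- **Against:** The cyclopropane has two bonds to the ring C benzylic carbon, and cleavage of the more substituted one would lead to six-membered closure through oxygen instead of ring B. C2 is set only by the trans preference of cation capture, so the step runs through the C2 cation. The strong acid threatens the silyl ether and invites Friedel–Crafts reactions of the electron-rich rings. Making A6 enantioenriched and converting the ester of A5 into an E-propenyl group (reduction, oxidation, olefination with the same geometry problem) add steps.
- **Comparison:** Mechanistically it depends on the pathway the chosen plan avoids, and it should be clearly longer.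

**Alternative 3:** The cut is C2–C3.
- **Forward step:** With Rh2(R-PTTL)4 or its enantiomer (a carboxylate dimer of divalent rhodium), the carbenoid from the aryldiazoacetate A8 would insert into a benzylic C–H bond of the OCH2 group of its ring C benzyl ether. This forms C2–C3 and closes ring B to the cis ester A7.
- **In favour:** It is a catalytic enantioselective C–C bond formation that creates both stereocentres in the ring-forming step from an achiral precursor, which is better than the chosen closure on that point. The reaction class is well established for cis-2-aryl-2,3-dihydrobenzofuran-3-carboxylates, so in reliability of enantiocontrol it is the equal of the transfer hydrogenation. Either antipode is available by choice of catalyst enantiomer, as in the chosen plan.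
- **Against:** The insertion delivers the cis isomer, so C3 of A7 must be epimerised. The ester must then be taken down to a methyl group (reduction, activation, hydride displacement) without disturbing the aryl bromide, followed by Suzuki–Miyaura propenylation and acetal removal. A8 is a diazo compound that must be made by diazo transfer and handled with care.
- **Comparison:** By a rough count it is the longest of the four; the chosen plan installs the C3 methyl group directly.

Key step: step 9

Assumption: the (S,S)-TsDPEN catalyst is taken to reduce this aryl ketone in its usual sense (S carbinol, as for simple aryl alkyl ketones), with Felkin–Anh matching at the α-centre; if the sense proved opposite, the (R,R)-catalyst would be used with no other change.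

## Route

Step 1
Reactants: 1 5-iodovanillin (4-hydroxy-3-iodo-5-methoxybenzaldehyde)
Product: 2 4-formyl-2-iodo-6-methoxyphenyl trifluoromethanesulfonate
Conditions: Tf2O (1.2 equiv), pyridine, CH2Cl2, 0 °C to rt
Reagents that add atoms: trifluoromethanesulfonic anhydride, O=S(=O)(OS(=O)(=O)C(F)(F)F)C(F)(F)F
Why: O-sulfonylation of a phenol; the para-formyl and ortho-iodo groups make the phenol acidic and pyridine-activated Tf2O triflates even hindered phenols. Doing this first installs the leaving group for the key step and keeps an oxidation-prone propenylphenol out of the route.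

Step 2
Reactants: 2 4-formyl-2-iodo-6-methoxyphenyl trifluoromethanesulfonate; 3 ethyltriphenylphosphonium bromide
Product: 5 2-iodo-6-methoxy-4-(prop-1-en-1-yl)phenyl trifluoromethanesulfonate (Z/E mixture), via ethylidenetriphenylphosphorane 4 (not isolated)
Conditions: 3 (1.3 equiv), NaN(SiMe3)2 (1.2 equiv), THF, 0 °C; then 2, −78 to 0 °C
Reagents that add atoms: none
Why: Wittig olefination with a non-stabilised ylide; the aldehyde para to the triflate is strongly electrophilic and should react at −78 °C, well before the ylide can attack sulfur. A Z-rich mixture is expected and is corrected in step 3.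

Step 3
Reactants: 5 2-iodo-6-methoxy-4-(prop-1-en-1-yl)phenyl trifluoromethanesulfonate (Z/E mixture)
Product: 6 2-iodo-6-methoxy-4-[(E)-prop-1-en-1-yl]phenyl trifluoromethanesulfonate
Conditions: PdCl2(MeCN)2 (5 mol%), CH2Cl2, rt
Reagents that add atoms: none
Why: Alkene geometric isomerisation catalysed by divalent palladium, which equilibrates β-methylstyrenes to the thermodynamically preferred E isomer. The catalyst stays divalent and so should not insert into the C–I or C–O triflate bonds.

Step 4
Reactants: 7 3-hydroxy-4,5-dimethoxybenzaldehyde
Product: 8 3,4-dimethoxy-5-(methoxymethoxy)benzaldehyde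
Conditions: MOMCl (1.5 equiv), i-Pr2NEt, CH2Cl2, 0 °C to rt
Reagents that add atoms: chloromethyl methyl ether, COCCl
Why: O-alkylation of a phenol (MOM protection); the acetal is inert to the Grignard reagent, the oxidant and the basic palladium steps that follow.

Step 5
Reactants: 8 3,4-dimethoxy-5-(methoxymethoxy)benzaldehyde
Product: 9 1-[3,4-dimethoxy-5-(methoxymethoxy)phenyl]propan-1-ol (racemic)
Conditions: EtMgBr (1.2 equiv), THF, 0 °C
Reagents that add atoms: ethylmagnesium bromide, CC[Mg]Br
Why: Grignard addition to an aromatic aldehyde; the stereocentre is formed as the racemate and is removed in step 6.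

Step 6
Reactants: 9 1-[3,4-dimethoxy-5-(methoxymethoxy)phenyl]propan-1-ol (racemic)
Product: 10 1-[3,4-dimethoxy-5-(methoxymethoxy)phenyl]propan-1-one
Conditions: MnO2 (activated, excess), CH2Cl2, rt
Reagents that add atoms: none
Why: Oxidation of a benzylic alcohol with MnO2, selective for the electron-rich benzylic position and neutral toward the acetal.

Step 7
Reactants: 6 2-iodo-6-methoxy-4-[(E)-prop-1-en-1-yl]phenyl trifluoromethanesulfonate; 10 1-[3,4-dimethoxy-5-(methoxymethoxy)phenyl]propan-1-one
Product: 11 1-[3,4-dimethoxy-5-(methoxymethoxy)phenyl]-2-[3-methoxy-5-((E)-prop-1-en-1-yl)-2-(trifluoromethylsulfonyloxy)phenyl]propan-1-one (racemic)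
Conditions: 6 (1.2 equiv), Pd2(dba)3 (2 mol%), Xantphos (5 mol%), K3PO4 (2.5 equiv), toluene, 80 °C
Reagents that add atoms: none
Why: Palladium-catalysed α-arylation of a ketone (Buchwald–Hartwig type): bisphosphine-ligated zerovalent palladium inserts into C–I far faster than into the hindered C–O triflate bond, K3PO4 deprotonates the ketone at palladium, and C–C reductive elimination forms the Cα–aryl bond. The weak, insoluble phosphate should not attack the S–O bond, and the slight excess of 6 keeps the catalyst on C–I so the triflate of 11 is not activated; the stereocentre is deliberately formed racemic.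

Step 8
Reactants: 11 1-[3,4-dimethoxy-5-(methoxymethoxy)phenyl]-2-[3-methoxy-5-((E)-prop-1-en-1-yl)-2-(trifluoromethylsulfonyloxy)phenyl]propan-1-one (racemic)
Product: 12 (1S,2S)-1-[3,4-dimethoxy-5-(methoxymethoxy)phenyl]-2-[3-methoxy-5-((E)-prop-1-en-1-yl)-2-(trifluoromethylsulfonyloxy)phenyl]propan-1-ol
Conditions: RuCl(p-cymene)[(S,S)-TsDPEN] (2 mol%), HCO2H/Et3N (1:2), DMF, 40 °C
Reagents that add atoms: none
Why: Noyori–Ikariya asymmetric transfer hydrogenation with dynamic kinetic resolution: excess amine epimerises the α-aryl ketone through its enol(ate), the (S,S) catalyst delivers hydride to the face that gives the (1S) carbinol, and the (2S) ketone is the matched enantiomer because hydride then arrives anti to the bulky ring A aryl group (Felkin–Anh). Both stereocentres should therefore emerge as the syn (1S,2S) pair; the triflate, the acetal and the unpolarised propenyl double bond are inert to the ruthenium hydride.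

Step 9
Reactants: 12 (1S,2S)-1-[3,4-dimethoxy-5-(methoxymethoxy)phenyl]-2-[3-methoxy-5-((E)-prop-1-en-1-yl)-2-(trifluoromethylsulfonyloxy)phenyl]propan-1-ol
Product: 13 (2S,3S)-2-[3,4-dimethoxy-5-(methoxymethoxy)phenyl]-7-methoxy-3-methyl-5-[(E)-prop-1-en-1-yl]-2,3-dihydrobenzofuran
Conditions: Pd2(dba)3 (2.5 mol%), t-BuXPhos (6 mol%), K3PO4 (2 equiv), toluene, 80 °C
Reagents that add atoms: none
Why: Zerovalent palladium bearing one t-BuXPhos inserts into the C7a–O bond of the aryl triflate, the carbinol binds to the arylpalladium centre and is deprotonated by K3PO4, and C–O reductive elimination from the six-membered oxapalladacycle forms O1–C7a. The closest known reaction type is the palladium-catalysed intramolecular etherification of aryl halides and sulfonates with secondary alcohols (Buchwald–Hartwig C–O coupling), established for five-membered rings. Ring B closes in a 5-exo sense, the alkoxide oxygen attacking the ring A carbon that bears the exocyclic leaving group. No stereocentre is created and no bond to C2 or C3 is made or broken, so the syn (1S,2S) arrangement of 12 is carried over as the trans (2S,3S) ring and the C2 benzylic cation is never formed. The step needs C–O reductive elimination to outrun β-hydride elimination of the benzylic alkoxide, which would return a ketone and open a path to epimerisation. The bulky di-tert-butylbiaryl phosphine and the two ortho substituents on the palladium-bound aryl group both accelerate reductive elimination, and a five-membered closure is the most favourable case. The poorly soluble phosphate keeps free alkoxide low so the S–O bond should not be attacked, the acetal keeps the ring C oxygen from competing as a nucleophile, and the propenyl group, meta to the reacting carbon, cannot insert intramolecularly.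

Step 10
Reactants: 13 (2S,3S)-2-[3,4-dimethoxy-5-(methoxymethoxy)phenyl]-7-methoxy-3-methyl-5-[(E)-prop-1-en-1-yl]-2,3-dihydrobenzofuran
Product: 14 5-[(2S,3S)-7-methoxy-3-methyl-5-((E)-prop-1-en-1-yl)-2,3-dihydrobenzofuran-2-yl]-2,3-dimethoxyphenol (target)
Conditions: HCl (ca. 1 M in MeOH), THF, rt
Reagents that add atoms: none
Why: Acid-catalysed acetal solvolysis (MOM removal); methanol captures the oxocarbenium ion as dimethoxymethane. Dilute acid at room temperature is chosen because aryl MOM ethers cleave under conditions where the C2–O1 ether and the propenyl group should not yet ionise; no stereocentre is touched.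

## Compound list

1 | 5-iodovanillin (4-hydroxy-3-iodo-5-methoxybenzaldehyde) | O=Cc1cc(I)c(O)c(OC)c1 | starting material
2 | 4-formyl-2-iodo-6-methoxyphenyl trifluoromethanesulfonate | O=Cc1cc(I)c(OS(=O)(=O)C(F)(F)F)c(OC)c1 | intermediate
3 | ethyltriphenylphosphonium bromide | CC[P+](c1ccccc1)(c1ccccc1)c1ccccc1.[Br-] | starting material
4 | ethylidenetriphenylphosphorane | CC=P(c1ccccc1)(c1ccccc1)c1ccccc1 | intermediate (not isolated)
5 | 2-iodo-6-methoxy-4-(prop-1-en-1-yl)phenyl trifluoromethanesulfonate, Z/E mixture (double-bond geometry not defined) | CC=Cc1cc(I)c(OS(=O)(=O)C(F)(F)F)c(OC)c1 | intermediate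
6 | 2-iodo-6-methoxy-4-[(E)-prop-1-en-1-yl]phenyl trifluoromethanesulfonate | C/C=C/c1cc(I)c(OS(=O)(=O)C(F)(F)F)c(OC)c1 | intermediate
7 | 3-hydroxy-4,5-dimethoxybenzaldehyde | O=Cc1cc(O)c(OC)c(OC)c1 | starting material
8 | 3,4-dimethoxy-5-(methoxymethoxy)benzaldehyde | O=Cc1cc(OCOC)c(OC)c(OC)c1 | intermediate
9 | 1-[3,4-dimethoxy-5-(methoxymethoxy)phenyl]propan-1-ol, racemic | CCC(O)c1cc(OCOC)c(OC)c(OC)c1 | intermediate
10 | 1-[3,4-dimethoxy-5-(methoxymethoxy)phenyl]propan-1-one | CCC(=O)c1cc(OCOC)c(OC)c(OC)c1 | intermediate
11 | 1-[3,4-dimethoxy-5-(methoxymethoxy)phenyl]-2-[3-methoxy-5-((E)-prop-1-en-1-yl)-2-(trifluoromethylsulfonyloxy)phenyl]propan-1-one, racemic | C/C=C/c1cc(OC)c(OS(=O)(=O)C(F)(F)F)c(c1)C(C)C(=O)c1cc(OCOC)c(OC)c(OC)c1 | intermediate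
12 | (1S,2S)-1-[3,4-dimethoxy-5-(methoxymethoxy)phenyl]-2-[3-methoxy-5-((E)-prop-1-en-1-yl)-2-(trifluoromethylsulfonyloxy)phenyl]propan-1-ol | C/C=C/c1cc(OC)c(OS(=O)(=O)C(F)(F)F)c(c1)[C@H](C)[C@H](O)c1cc(OCOC)c(OC)c(OC)c1 | intermediate
13 | (2S,3S)-2-[3,4-dimethoxy-5-(methoxymethoxy)phenyl]-7-methoxy-3-methyl-5-[(E)-prop-1-en-1-yl]-2,3-dihydrobenzofuran | C/C=C/c1cc(OC)c2c(c1)[C@H](C)[C@@H](c1cc(OCOC)c(OC)c(OC)c1)O2 | intermediate
14 | 5-[(2S,3S)-7-methoxy-3-methyl-5-((E)-prop-1-en-1-yl)-2,3-dihydrobenzofuran-2-yl]-2,3-dimethoxyphenol | C/C=C/c1cc(OC)c2c(c1)[C@H](C)[C@@H](c1cc(O)c(OC)c(OC)c1)O2 | target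

## Step count and least certain steps

Total: 10 steps. Longest linear sequence: 7 steps (steps 1, 2, 3, 7, 8, 9, 10; the ring C branch through steps 4, 5, 6 is equally long).

**Step 9 (key step).** The most likely failure is β-hydride elimination from the arylpalladium alkoxide, since the carbinol C–H is benzylic. It would reduce the triflate-bearing carbon, oxidise the alcohol, and could erode configuration by re-addition. Base-induced S–O cleavage of the triflate before palladium inserts is the second risk.

Fallback: from 12, cleave the sulfonate with Et4NOH in dioxane at rt to (1S,2S)-2-[2-hydroxy-3-methoxy-5-((E)-prop-1-en-1-yl)phenyl]-1-[3,4-dimethoxy-5-(methoxymethoxy)phenyl]propan-1-ol F1. Then close ring B by acid-catalysed cyclodehydration (catalytic TsOH, CH2Cl2, 0 °C, short contact). The carbinol on the trioxygenated ring C ionises and the phenol captures the cation on the face opposite the C3 methyl group, so the fixed C3 centre dictates the trans ring. The route is rejoined at 13. This accepts the C2 cation that the main plan avoids; the low temperature is meant to let phenol capture outrun elimination or a hydride shift from C3.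

**Step 7.** The most likely failures are insertion of palladium into the C–O triflate bond once C–I has reacted, followed by O-arylation of the product enolate (an aromatising ring closure), and loss of the triflyl group to base. A monophosphine catalyst based on P(t-Bu)3, which is known to prefer halides over triflates, is the ligand-level remedy.

Fallback (the sulfonate is introduced only after the C–C bond):
- From 1, silylate the phenol (i-Pr3SiCl, imidazole, DMF) to 3-iodo-5-methoxy-4-(triisopropylsilyloxy)benzaldehyde F2.
- Olefinate with 4 as in step 2 to [2-iodo-6-methoxy-4-(prop-1-en-1-yl)phenoxy]triisopropylsilane (Z/E mixture) F3.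
- Isomerise as in step 3 to [2-iodo-6-methoxy-4-((E)-prop-1-en-1-yl)phenoxy]triisopropylsilane F4.
- Couple F4 with 10 under the conditions of step 7 to racemic 1-[3,4-dimethoxy-5-(methoxymethoxy)phenyl]-2-[3-methoxy-5-((E)-prop-1-en-1-yl)-2-(triisopropylsilyloxy)phenyl]propan-1-one F5.
- Treat F5 with CsF and PhNTf2 in DMF at rt. This unmasks 2-[2-hydroxy-3-methoxy-5-((E)-prop-1-en-1-yl)phenyl]-1-[3,4-dimethoxy-5-(methoxymethoxy)phenyl]propan-1-one F6 (as its phenoxide, not isolated) and triflates it in the same flask, rejoining the route at 11.

**Step 8.** The most likely failure is epimerisation of the α-centre that is too slow relative to hydride transfer, so the reaction behaves as a plain kinetic resolution and stalls or loses diastereoselectivity. Slow reduction of the hindered ketone is the second risk.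

Fallback: from 11, reduce with LiBH(s-Bu)3 in THF at −78 °C. Felkin–Anh control should give the racemic syn alcohol, that is 12 together with its enantiomer (1R,2R)-1-[3,4-dimethoxy-5-(methoxymethoxy)phenyl]-2-[3-methoxy-5-((E)-prop-1-en-1-yl)-2-(trifluoromethylsulfonyloxy)phenyl]propan-1-ol F7. Preparative chromatography on a chiral stationary phase separates the two, and the route is rejoined at 12. F7 can be oxidised back to 11 with Dess–Martin periodinane and recycled.

**Step 10.** The most likely failure is acid-induced ionisation of the C2–O1 bond (epimerisation or ring opening by methanol) or protonation of the propenyl group during acetal cleavage.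

Fallback (the protecting group is exchanged where acid is harmless):
- From 11, where the propenyl group sits on the electron-poor triflate-bearing ring and no benzylic ether exists, remove the acetal with HCl in MeOH at rt to racemic 1-(3-hydroxy-4,5-dimethoxyphenyl)-2-[3-methoxy-5-((E)-prop-1-en-1-yl)-2-(trifluoromethylsulfonyloxy)phenyl]propan-1-one F8.
- Silylate (i-Pr3SiCl, imidazole, DMF) to racemic 1-[3,4-dimethoxy-5-(triisopropylsilyloxy)phenyl]-2-[3-methoxy-5-((E)-prop-1-en-1-yl)-2-(trifluoromethylsulfonyloxy)phenyl]propan-1-one F9.
- Apply the conditions of step 8 to reach (1S,2S)-1-[3,4-dimethoxy-5-(triisopropylsilyloxy)phenyl]-2-[3-methoxy-5-((E)-prop-1-en-1-yl)-2-(trifluoromethylsulfonyloxy)phenyl]propan-1-ol F10.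
- Apply the conditions of step 9 to reach (2S,3S)-2-[3,4-dimethoxy-5-(triisopropylsilyloxy)phenyl]-7-methoxy-3-methyl-5-((E)-prop-1-en-1-yl)-2,3-dihydrobenzofuran F11.
- Finish with Bu4NF in THF at 0 °C, which rejoins the route at 14 without any acid.

## Further compounds

F1 | step 9 | (1S,2S)-2-[2-hydroxy-3-methoxy-5-((E)-prop-1-en-1-yl)phenyl]-1-[3,4-dimethoxy-5-(methoxymethoxy)phenyl]propan-1-ol | C/C=C/c1cc(OC)c(O)c(c1)[C@H](C)[C@H](O)c1cc(OCOC)c(OC)c(OC)c1
F2 | step 7 | 3-iodo-5-methoxy-4-(triisopropylsilyloxy)benzaldehyde | O=Cc1cc(I)c(O[Si](C(C)C)(C(C)C)C(C)C)c(OC)c1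
F3 | step 7 | [2-iodo-6-methoxy-4-(prop-1-en-1-yl)phenoxy]triisopropylsilane, Z/E mixture | CC=Cc1cc(I)c(O[Si](C(C)C)(C(C)C)C(C)C)c(OC)c1
F4 | step 7 | [2-iodo-6-methoxy-4-((E)-prop-1-en-1-yl)phenoxy]triisopropylsilane | C/C=C/c1cc(I)c(O[Si](C(C)C)(C(C)C)C(C)C)c(OC)c1
F5 | step 7 | 1-[3,4-dimethoxy-5-(methoxymethoxy)phenyl]-2-[3-methoxy-5-((E)-prop-1-en-1-yl)-2-(triisopropylsilyloxy)phenyl]propan-1-one, racemic | C/C=C/c1cc(OC)c(O[Si](C(C)C)(C(C)C)C(C)C)c(c1)C(C)C(=O)c1cc(OCOC)c(OC)c(OC)c1
F6 | step 7 | 2-[2-hydroxy-3-methoxy-5-((E)-prop-1-en-1-yl)phenyl]-1-[3,4-dimethoxy-5-(methoxymethoxy)phenyl]propan-1-one, racemic | C/C=C/c1cc(OC)c(O)c(c1)C(C)C(=O)c1cc(OCOC)c(OC)c(OC)c1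
F7 | step 8 | (1R,2R)-1-[3,4-dimethoxy-5-(methoxymethoxy)phenyl]-2-[3-methoxy-5-((E)-prop-1-en-1-yl)-2-(trifluoromethylsulfonyloxy)phenyl]propan-1-ol | C/C=C/c1cc(OC)c(OS(=O)(=O)C(F)(F)F)c(c1)[C@@H](C)[C@@H](O)c1cc(OCOC)c(OC)c(OC)c1
F8 | step 10 | 1-(3-hydroxy-4,5-dimethoxyphenyl)-2-[3-methoxy-5-((E)-prop-1-en-1-yl)-2-(trifluoromethylsulfonyloxy)phenyl]propan-1-one, racemic | C/C=C/c1cc(OC)c(OS(=O)(=O)C(F)(F)F)c(c1)C(C)C(=O)c1cc(O)c(OC)c(OC)c1
F9 | step 10 | 1-[3,4-dimethoxy-5-(triisopropylsilyloxy)phenyl]-2-[3-methoxy-5-((E)-prop-1-en-1-yl)-2-(trifluoromethylsulfonyloxy)phenyl]propan-1-one, racemic | C/C=C/c1cc(OC)c(OS(=O)(=O)C(F)(F)F)c(c1)C(C)C(=O)c1cc(O[Si](C(C)C)(C(C)C)C(C)C)c(OC)c(OC)c1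
F10 | step 10 | (1S,2S)-1-[3,4-dimethoxy-5-(triisopropylsilyloxy)phenyl]-2-[3-methoxy-5-((E)-prop-1-en-1-yl)-2-(trifluoromethylsulfonyloxy)phenyl]propan-1-ol | C/C=C/c1cc(OC)c(OS(=O)(=O)C(F)(F)F)c(c1)[C@H](C)[C@H](O)c1cc(O[Si](C(C)C)(C(C)C)C(C)C)c(OC)c(OC)c1
F11 | step 10 | (2S,3S)-2-[3,4-dimethoxy-5-(triisopropylsilyloxy)phenyl]-7-methoxy-3-methyl-5-((E)-prop-1-en-1-yl)-2,3-dihydrobenzofuran | C/C=C/c1cc(OC)c2c(c1)[C@H](C)[C@@H](c1cc(O[Si](C(C)C)(C(C)C)C(C)C)c(OC)c(OC)c1)O2
A1 | alternative 1 | (2S,3S)-5-bromo-2-[3-(tert-butyldimethylsilyloxy)-4,5-dimethoxyphenyl]-7-methoxy-3-methyl-2,3-dihydrobenzofuran | Brc1cc(OC)c2c(c1)[C@H](C)[C@@H](c1cc(O[Si](C)(C)C(C)(C)C)c(OC)c(OC)c1)O2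
A2 | alternative 1 | 4-bromo-2-methoxy-6-[1-(4-methylphenylsulfonyl)ethyl]phenol, racemic | CC(c1cc(Br)cc(OC)c1O)S(=O)(=O)c1ccc(C)cc1
A3 | alternative 1 | 4-bromo-6-ethylidene-2-methoxycyclohexa-2,4-dien-1-one | CC=C1C=C(Br)C=C(OC)C1=O
A4 | alternative 1 | (2S,5S)-1-[3-(tert-butyldimethylsilyloxy)-4,5-dimethoxybenzyl]-2,5-dimethylthiolanium trifluoromethanesulfonate (drawn as one enantiomer of the sulfide; the antipode would be used if the sense of induction required it) | C[C@H]1CC[C@H](C)[S+]1Cc1cc(O[Si](C)(C)C(C)(C)C)c(OC)c(OC)c1.[O-]S(=O)(=O)C(F)(F)F
A5 | alternative 2 | methyl (2S,3S)-2-[3-(tert-butyldimethylsilyloxy)-4,5-dimethoxyphenyl]-7-methoxy-3-methyl-2,3-dihydrobenzofuran-5-carboxylate | COC(=O)c1cc(OC)c2c(c1)[C@H](C)[C@@H](c1cc(O[Si](C)(C)C(C)(C)C)c(OC)c(OC)c1)O2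
A6 | alternative 2 | methyl 3-[(1R,2R)-2-(3-(tert-butyldimethylsilyloxy)-4,5-dimethoxyphenyl)cyclopropyl]-4-hydroxy-5-methoxybenzoate | COC(=O)c1cc(OC)c(O)c(c1)[C@@H]1C[C@H]1c1cc(O[Si](C)(C)C(C)(C)C)c(OC)c(OC)c1
A7 | alternative 3 | methyl (2S,3R)-5-bromo-2-[3,4-dimethoxy-5-(methoxymethoxy)phenyl]-7-methoxy-2,3-dihydrobenzofuran-3-carboxylate (cis) | Brc1cc(OC)c2c(c1)[C@@H](C(=O)OC)[C@@H](c1cc(OCOC)c(OC)c(OC)c1)O2
A8 | alternative 3 | methyl 2-[5-bromo-2-(3,4-dimethoxy-5-(methoxymethoxy)benzyloxy)-3-methoxyphenyl]-2-diazoacetate | COC(=O)C(=[N+]=[N-])c1cc(Br)cc(OC)c1OCc1cc(OCOC)c(OC)c(OC)c1
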